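**Plan**

- Retrosynthetic cuts, in order: (i) the enol-ether O–C(sp2) bond of the dihydropyran, giving a C4 tertiary alcohol and a 2-alkyl trione; (ii) the trione ring bond C2–C3 (ketone–ester Claisen); (iii) the chain bond between the C1 carbonyl and its CMe2 neighbour (aldol, then oxidation); (iv) the C4–O and C5–C1′ bonds (oxa-Diels–Alder on caryophyllene).
- Enabling feature: the tetramethylcyclohexanetrione ring is joined to the rest only at two adjacent atoms, C2 (bonded to C1′) and a flanking carbonyl carbon (the later enol-ether carbon). Its three carbonyls are mutually 1,3 and separated by quaternary CMe2 carbons, so the opened chain has one enolisable CH2 and an ester six atoms away.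
- Forward order: a temporary δ-lactone ring is built on the ring E-alkene of (−)-β-caryophyllene, then opened to a silyl-protected aldehyde. The C7 keto-ester arm is joined by aldol and oxidised, the carbocyclic trione ring is closed, and the dihydropyran ring is closed last.
- Stereochemistry: C1 and C9 come from natural (−)-β-caryophyllene. C4, C5 and C1′ are set together in the cycloaddition, and no later step breaks a bond at these centres.

Key step: step 9

Labels: caryophyllane numbering (C4 = oxygenated quaternary carbon, C5 = adjacent CH, C8 = methylene-bearing carbon, C1/C9 = ring-fusion carbons); C1′ = isopropyl-bearing carbon; trione ring C1–C6 with C2 bonded to C1′.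

Assumption: the 2-alkyl trione intermediates are drawn as triketones although they should be largely enolised, and the aldol product is carried as a mixture of carbinol epimers because that centre is oxidised in the following step.

**Route**

Step 1
Reactants: 1 Meldrum's acid (2,2-dimethyl-1,3-dioxane-4,6-dione); 2 isobutyraldehyde
Product: 3 2,2-dimethyl-5-(2-methylpropylidene)-1,3-dioxane-4,6-dione (isobutylidene Meldrum's acid)
Conditions: piperidinium acetate (cat.), CH2Cl2, 4 Å MS, 0 °C → rt
Reagents that add atoms: none
Why: Knoevenagel condensation of the strongly C–H acidic dioxanedione with an α-branched aldehyde, run with a slight excess of aldehyde and water removal so that the alkylidene compound is not consumed by a second Michael addition; no stereocentre is formed.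

Step 2
Reactants: 3 isobutylidene Meldrum's acid; 4 (−)-β-caryophyllene ((1R,9S), E ring alkene)
Product: 7 caryophyllane-fused δ-lactone (4-isopropyl-tetrahydropyran-2-one trans-fused across C4–C5; ring O on C4; 1R,4R,5S,9S,1′R), via dioxinone cycloadduct 5 (not isolated), via carboxy lactone 6 (not isolated)
Conditions: 4 (2 equiv), PhMe, rt → 60 °C; then pyridine–H2O (10:1), 100 °C
Reagents that add atoms: none
Why: Inverse-electron-demand oxa-Diels–Alder reaction of the 2-alkylidene-1,3-dicarbonyl heterodiene with the strained E-trisubstituted ring alkene (the exocyclic methylene is far less reactive), oxygen bonding to the more substituted C4 and the isopropyl-bearing carbon to C5; suprafacial addition to the E-alkene fixes the C4 methyl and H-5 trans, attack on the exposed alkene face (the one that is also epoxidised preferentially) should give 4R,5S, and the transition state with isopropyl outward on the heterodiene and the dioxanedione over the C4-methyl/C6 edge gives 1′R (H-1′ cis to H-5), after which hydrolysis of the ketene acetal releases acetone and the malonic half-acid decarboxylates; isomers from the other face or orientation are to be removed here by chromatography.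

Step 3
Reactants: 7 δ-lactone
Product: 8 hydroxy Weinreb amide, (3R)-3-[(1R,4R,5S,9S)-4-hydroxy-4,11,11-trimethyl-8-methylenebicyclo[7.2.0]undecan-5-yl]-N-methoxy-N,4-dimethylpentanamide
Conditions: MeNH(OMe)·HCl, AlMe3, CH2Cl2, 0 °C → rt; aq. Rochelle salt
Reagents that add atoms: N,O-dimethylhydroxylamine hydrochloride, CNOC.Cl
Why: Weinreb aminolysis of a lactone by the aluminium amide, which attacks the unhindered CH2–C(=O) acyl carbon and releases the tertiary C4 alkoxide without touching any stereocentre; the crude product is silylated at once to prevent relactonisation.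

Step 4
Reactants: 8 hydroxy Weinreb amide
Product: 9 triethylsilyl ether of 8 (C4–OSiEt3)
Conditions: TESOTf, 2,6-lutidine, CH2Cl2, −78 → 0 °C
Reagents that add atoms: triethylsilyl trifluoromethanesulfonate, CC[Si](CC)(CC)OS(=O)(=O)C(F)(F)F
Why: Silyl triflate/lutidine silylation is the standard method for a hindered tertiary alcohol, and the ether keeps the C4 oxygen from adding to the chain carbonyls in all later basic steps.

Step 5
Reactants: 9 silylated Weinreb amide
Product: 10 aldehyde, (3R)-4-methyl-3-[(1R,4R,5S,9S)-4,11,11-trimethyl-8-methylene-4-(triethylsilyloxy)bicyclo[7.2.0]undecan-5-yl]pentanal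
Conditions: DIBAL-H, THF, −78 °C; aq. Rochelle salt
Reagents that add atoms: none
Why: Hydride reduction of a Weinreb amide stops at the chelated tetrahedral adduct, which gives the aldehyde only on work-up, so over-reduction is avoided and the alkene and silyl ether are untouched.

Step 6
Reactants: 11 methyl isobutyrate; 12 isobutyryl chloride
Product: 13 methyl 2,2,4-trimethyl-3-oxopentanoate
Conditions: LDA, THF, −78 °C; then cannulated into 12, THF, −78 °C → rt
Reagents that add atoms: none
Why: C-acylation of a fully substituted lithium ester enolate by an acid chloride (crossed Claisen-type acylation), done by inverse addition so that the enolate always meets excess electrophile; the product has no C–H between its carbonyls and cannot quench the enolate there.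

Step 7
Reactants: 10 aldehyde; 13 methyl 2,2,4-trimethyl-3-oxopentanoate
Product: 14 aldol adduct, methyl (7R)-5-hydroxy-2,2,4,4,8-pentamethyl-3-oxo-7-[(1R,4R,5S,9S)-4,11,11-trimethyl-8-methylene-4-(triethylsilyloxy)bicyclo[7.2.0]undecan-5-yl]nonanoate (both C5-carbinol epimers)
Conditions: 13, LDA, THF, −78 → 0 → −78 °C; then 10, −78 °C; AcOH, −78 °C
Reagents that add atoms: none
Why: Directed aldol addition of the preformed lithium enolate of the isopropyl ketone (the only enolisable position of 13) to the unhindered aldehyde, quenched cold to forestall retro-aldol and attack of the aldolate on the ester; the new carbinol centre is formed without control and is destroyed in step 8.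

Step 8
Reactants: 14 aldol adduct
Product: 15 diketo ester, methyl (7R)-2,2,4,4,8-pentamethyl-3,5-dioxo-7-[(1R,4R,5S,9S)-4,11,11-trimethyl-8-methylene-4-(triethylsilyloxy)bicyclo[7.2.0]undecan-5-yl]nonanoate
Conditions: DMP, NaHCO3, CH2Cl2, 0 °C → rt
Reagents that add atoms: none
Why: Dess–Martin oxidation of a hindered secondary alcohol under buffered, non-basic conditions gives the 2,2-dimethyl-1,3-diketone without retro-aldol, and neither the silyl ether nor the alkene is affected.

Step 9
Reactants: 15 diketo ester
Product: 16 silyl-protected 2-alkyl syncarpic acid, 4,4,6,6-tetramethyl-2-[(1R)-2-methyl-1-[(1R,4R,5S,9S)-4,11,11-trimethyl-8-methylene-4-(triethylsilyloxy)bicyclo[7.2.0]undecan-5-yl]propyl]cyclohexane-1,3,5-trione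
Conditions: KOt-Bu (2.5 equiv), THF, 0 °C → rt; cold dil. HCl to pH 3
Reagents that add atoms: none
Why: tert-Butoxide removes a proton from the only enolisable position of 15, the C2 methylene (every other α-carbon is quaternary), and the ketone enolate adds to the terminal methyl ester; loss of methoxide gives the trione, which is deprotonated at once to its stabilised enolate. This is a ketone–ester Claisen (Dieckmann-type) condensation, the classical entry to syncarpic acid and its 2-alkyl derivatives. The one ring formed, the carbocycle C1–C6, closes in a 6-(enolendo)-exo-trig mode with formation of the C2–C3 bond. No stereocentre is created (C2 carries two identical ring arms and is enolised), and C4, C5 and C1′ are not acidic and keep their configuration. The step needs C-acylation to outrun retro-Claisen cleavage of the non-enolisable 1,3-dicarbonyl units: the bulky, weakly nucleophilic base, the aprotic solvent and the irreversible deprotonation of the product secure this, and any O-acylated enol lactone is reopened by the liberated methoxide and funnelled to the trione enolate. The silyl ether is essential, because a free C4 alkoxide would add to the C1 ketone and fragment the chain back to lactone 7 and the enolate of 13.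

Step 10
Reactants: 16 silyl-protected 2-alkyl syncarpic acid
Product: 18 myrtucommulone K (1R,4R,5S,9S,1′R), via hydroxy trione 17 (not isolated)
Conditions: HF·pyridine, pyridine, THF, 0 °C → rt; then PPTS (cat.), PhMe, 4 Å MS, 60 °C
Reagents that add atoms: none
Why: Fluoride-mediated desilylation frees the tertiary hydroxyl, which then undergoes the known acid-catalysed cyclodehydration of 2-(3-hydroxyalkyl)-1,3-diones to cyclic vinylogous esters (addition to either of the two equivalent flanking carbonyls, then loss of water); the C4–O bond is never broken, so C4 keeps its configuration, and the mild acid is chosen to spare the exocyclic methylene.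

**Compound list**

1 | Meldrum's acid | CC1(C)OC(=O)CC(=O)O1 | starting material
2 | isobutyraldehyde | CC(C)C=O | starting material
3 | 2,2-dimethyl-5-(2-methylpropylidene)-1,3-dioxane-4,6-dione | CC(C)C=C1C(=O)OC(C)(C)OC1=O | intermediate
4 | (−)-β-caryophyllene | C=C1CC/C=C(\C)CC[C@@H]2[C@@H]1CC2(C)C | starting material
5 | dioxinone cycloadduct (pyrano[2,3-d][1,3]dioxin-4-one fused across C4–C5; 1R,4R,5S,9S,1′R) | C=C1CC[C@H]2[C@@H](C(C)C)C3=C(O[C@]2(C)CC[C@@H]2[C@@H]1CC2(C)C)OC(C)(C)OC3=O | intermediate
6 | carboxy lactone (α-carboxy δ-lactone, α-centre undefined) | C=C1CC[C@H]2[C@@H](C(C)C)C(C(=O)O)C(=O)O[C@]2(C)CC[C@@H]2[C@@H]1CC2(C)C | intermediate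
7 | caryophyllane-fused δ-lactone (1R,4R,5S,9S,1′R) | C=C1CC[C@H]2[C@@H](C(C)C)CC(=O)O[C@]2(C)CC[C@@H]2[C@@H]1CC2(C)C | intermediate
8 | hydroxy Weinreb amide | C=C1CC[C@@H]([C@@H](C(C)C)CC(=O)N(C)OC)[C@](C)(O)CC[C@@H]2[C@@H]1CC2(C)C | intermediate
9 | triethylsilyl ether of the Weinreb amide | C=C1CC[C@@H]([C@@H](C(C)C)CC(=O)N(C)OC)[C@](C)(O[Si](CC)(CC)CC)CC[C@@H]2[C@@H]1CC2(C)C | intermediate
10 | silyloxy aldehyde | C=C1CC[C@@H]([C@@H](C(C)C)CC=O)[C@](C)(O[Si](CC)(CC)CC)CC[C@@H]2[C@@H]1CC2(C)C | intermediate
11 | methyl isobutyrate | COC(=O)C(C)C | starting material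
12 | isobutyryl chloride | CC(C)C(=O)Cl | starting material
13 | methyl 2,2,4-trimethyl-3-oxopentanoate | COC(=O)C(C)(C)C(=O)C(C)C | intermediate
14 | aldol adduct (carbinol epimers) | C=C1CC[C@@H]([C@@H](C(C)C)CC(O)C(C)(C)C(=O)C(C)(C)C(=O)OC)[C@](C)(O[Si](CC)(CC)CC)CC[C@@H]2[C@@H]1CC2(C)C | intermediate
15 | silyloxy diketo ester (Dieckmann precursor) | C=C1CC[C@@H]([C@@H](C(C)C)CC(=O)C(C)(C)C(=O)C(C)(C)C(=O)OC)[C@](C)(O[Si](CC)(CC)CC)CC[C@@H]2[C@@H]1CC2(C)C | intermediate
16 | silyl-protected 2-alkyl syncarpic acid (Dieckmann product) | C=C1CC[C@@H]([C@@H](C(C)C)C2C(=O)C(C)(C)C(=O)C(C)(C)C2=O)[C@](C)(O[Si](CC)(CC)CC)CC[C@@H]2[C@@H]1CC2(C)C | intermediate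
17 | hydroxy trione (2-alkyl syncarpic acid with free C4 tertiary alcohol) | C=C1CC[C@@H]([C@@H](C(C)C)C2C(=O)C(C)(C)C(=O)C(C)(C)C2=O)[C@](C)(O)CC[C@@H]2[C@@H]1CC2(C)C | intermediate
18 | myrtucommulone K | C=C1CC[C@H]2[C@@H](C(C)C)C3=C(O[C@]2(C)CC[C@@H]2[C@@H]1CC2(C)C)C(C)(C)C(=O)C(C)(C)C3=O | target

**Step count**

Total: 10 steps. Longest linear sequence: 9 steps (1, 2, 3, 4, 5, 7, 8, 9, 10); step 6 is a one-step side branch.

**Steps most likely to fail**

Step 9. The hindered enolate may fail to reach the neopentyl-type ester carbonyl, while alkoxide cleaves the non-enolisable 1,3-dicarbonyl units by retro-Claisen fragmentation. The fallback keeps the C2–C3 ring bond but changes the acceptor from an ester to a nitrile. This is a Thorpe-type closure, known from the base cyclisation of 5-oxo nitriles to 3-aminocyclohex-2-enones, and it liberates no alkoxide. It sets out from aldehyde 10. Isobutyronitrile (purchased) is deprotonated with LDA and acylated with 12 to give 2,2,4-trimethyl-3-oxopentanenitrile F1. The lithium enolate of F1 is added to 10 at −78 °C to give the hydroxy keto nitrile F2, which Dess–Martin periodinane oxidises to the diketo nitrile F3. LiHMDS in THF then adds the C2 enolate to the nitrile and gives the cyclic enaminone F4. Warm dilute HCl in THF hydrolyses the vinylogous amide and removes the silyl group, giving 17, where the route is rejoined for the cyclodehydration stage of step 10.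

Step 2. The cycloaddition may discriminate poorly between the two alkene faces and between the two orientations of the isopropyl group, or the strongly enophilic heterodiene may be diverted into an ene reaction at the exocyclic methylene. The fallback sets out from 4 and uses a heterodiene that already contains the complete trione. Syncarpic acid (4,4,6,6-tetramethylcyclohexane-1,3,5-trione, purchased) is condensed with 2 under Knoevenagel conditions to 2-(2-methylpropylidene)-4,4,6,6-tetramethylcyclohexane-1,3,5-trione F5. This is heated with 4 in an oxa-Diels–Alder reaction of the type known for cyclic 2-alkylidene-1,3-diones with this alkene. Addition across C4=C5 gives 18 directly, so the route is rejoined at 18 and stereoisomers are separated once, on the final compound. This reserve path gives up the late ring closure and does not by itself cure a selectivity problem.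

Step 7. Slow addition of the tetrasubstituted lithium enolate and retro-aldol reversal may prevent the carbon–carbon bond from forming, and the lithium aldolate may cyclise onto the methyl ester. The fallback replaces the basic, reversible aldol by an irreversible Lewis-acid Mukaiyama aldol. It sets out from 13, which TMSOTf and Et3N in CH2Cl2 convert into its silyl enol ether, methyl 2,2,4-trimethyl-3-(trimethylsilyloxy)pent-3-enoate F6. F6 is added to 10 with BF3·OEt2 in CH2Cl2 at −78 °C, and aqueous work-up gives 14, rejoining the route before step 8.

**Further compounds**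

F1 | step 9 | 2,2,4-trimethyl-3-oxopentanenitrile | CC(C)C(=O)C(C)(C)C#N
F2 | step 9 | silyloxy hydroxy keto nitrile (carbinol epimers) | C=C1CC[C@@H]([C@@H](C(C)C)CC(O)C(C)(C)C(=O)C(C)(C)C#N)[C@](C)(O[Si](CC)(CC)CC)CC[C@@H]2[C@@H]1CC2(C)C
F3 | step 9 | silyloxy diketo nitrile | C=C1CC[C@@H]([C@@H](C(C)C)CC(=O)C(C)(C)C(=O)C(C)(C)C#N)[C@](C)(O[Si](CC)(CC)CC)CC[C@@H]2[C@@H]1CC2(C)C
F4 | step 9 | cyclic enaminone (3-amino-2-alkyl-4,4,6,6-tetramethylcyclohex-2-ene-1,5-dione, silyl ether) | C=C1CC[C@@H]([C@@H](C(C)C)C2=C(N)C(C)(C)C(=O)C(C)(C)C2=O)[C@](C)(O[Si](CC)(CC)CC)CC[C@@H]2[C@@H]1CC2(C)C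
F5 | step 2 | 2-(2-methylpropylidene)-4,4,6,6-tetramethylcyclohexane-1,3,5-trione | CC(C)C=C1C(=O)C(C)(C)C(=O)C(C)(C)C1=O
F6 | step 7 | methyl 2,2,4-trimethyl-3-(trimethylsilyloxy)pent-3-enoate | COC(=O)C(C)(C)C(O[Si](C)(C)C)=C(C)C
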